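**Retrosynthetic overview**

1. All four ring C–O bonds of the target (oxirane oxygen on C1/C6, OH on C2, OBz on C3) lie on one face. The oxirane is therefore opened first, to a cyclohexa-1,3-diene whose free C2–OH can direct a syn epoxidation of the C1=C6 bond and set both oxirane stereocentres in one event.
2. The C3 benzoate is traced back to site-selective acylation of the distal hydroxyl of a cis-diol.
3. Key disconnection: the bond between the exocyclic CH2 and ring carbon C1, made by Stille coupling of a vinylic bromide with (tributylstannyl)methyl benzoate. The enabling feature is that the quaternary oxirane carbon C1 of the six-membered ring is an sp2 diene carbon before epoxidation, and the adjacent cis C2–O/C3–O pair is exactly the cis-diol that an arene dioxygenase places next to the halogen of bromobenzene, so C1 can enter as the C–Br carbon of an enantiopure bromodiene-diol.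
4. Ring order: the carbocycle is the benzene ring of bromobenzene, dearomatised enzymatically (this sets C2 and C3); the oxirane ring is closed last.

Key step: step 3

Assumption (remark on the chemistry): the recombinant toluene-dioxygenase strain that converts bromobenzene into its cis-dihydrodiol is available. The same diol has also been offered commercially; if it is bought, step 1 falls away.

Step 1
Reactants: 1 bromobenzene
Product: 2 (1S,2S)-3-bromocyclohexa-3,5-diene-1,2-diol (cis-diol)
Conditions: whole cells of E. coli JM109(pDTG601) expressing toluene dioxygenase, glucose, air, mineral salts medium, pH 7, 30 °C; EtOAc extraction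
Reagents that add atoms: dioxygen, O=O
Why: Enzymatic dearomatising arene cis-dihydroxylation: toluene dioxygenase delivers both atoms of one O2 molecule to the same face of the C2–C3 bond of bromobenzene, so the diol is cis by mechanism and the enzyme pocket fixes both new carbinol centres as (1S,2S), the configuration needed for C2 and C3 of the target.

Step 2
Reactants: 3 (tributylstannyl)methanol
Product: 4 (tributylstannyl)methyl benzoate
Conditions: BzCl, pyridine, DMAP (cat.), CH2Cl2, 0 °C to rt
Reagents that add atoms: benzoyl chloride, O=C(Cl)c1ccccc1
Why: Nucleophilic acyl substitution (DMAP-catalysed O-benzoylation) of a primary alcohol; the tetraalkyltin unit is inert to BzCl/pyridine and no stereocentre is involved.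

Step 3
Reactants: 2 (1S,2S)-3-bromocyclohexa-3,5-diene-1,2-diol; 4 (tributylstannyl)methyl benzoate
Product: 5 [(5S,6R)-5,6-dihydroxycyclohexa-1,3-dien-1-yl]methyl benzoate (cis-diol)
Conditions: Pd2(dba)3 (2.5 mol %), AsPh3 (20 mol %), CuI (10 mol %), NMP, 50 °C, degassed, dark
Reagents that add atoms: none
Why: Stille cross-coupling: zerovalent palladium inserts into the vinylic C–Br bond of 2, the benzoyloxymethyl group passes from tin to the divalent palladium centre (CuI assisting the transfer), and reductive elimination forges the C(sp2)–CH2 bond. The closest known reaction type is the Stille coupling of (hydroxymethyl)- and (acyloxymethyl)tributylstannanes with aryl and alkenyl halides, together with Stille couplings of halocyclohexadiene cis-diols. No ring is closed and no stereocentre is created; the two carbinol centres are spectators because no bond to them is made or broken, and the position of the new trisubstituted alkene is fixed by the C–Br carbon. The step needs group selectivity at tin, which the α-oxygen (and the ester carbonyl contact to tin) should secure by making CH2OBz transfer far faster than butyl. It also needs C–Br insertion to outrun ionisation of allylic C–O bonds, which is secured because 2 carries only free hydroxyls and the primary dienylic benzoate of the product should ionise much more slowly than the bromide reacts at 50 °C. The neutral, non-acidic medium should keep the acid-labile diene-diol from dehydrating to a phenol.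

Step 4
Reactants: 5 [(5S,6R)-5,6-dihydroxycyclohexa-1,3-dien-1-yl]methyl benzoate
Product: 6 [(5S,6R)-5-(benzoyloxy)-6-hydroxycyclohexa-1,3-dien-1-yl]methyl benzoate (cis)
Conditions: BzCl (1.05 equiv), 2,4,6-collidine, CH2Cl2, −40 °C
Reagents that add atoms: benzoyl chloride, O=C(Cl)c1ccccc1
Why: Kinetically controlled regioselective O-acylation (nucleophilic acyl substitution): the distal C5 hydroxyl is pseudoequatorial and unhindered, whereas the C6 hydroxyl is pseudoaxial and flanked by the substituted sp2 carbon C1, so one equivalent of BzCl at low temperature should acylate C5–OH, in line with the known distal-selective protection of 3-substituted cyclohexadiene cis-diols; no stereocentre is touched.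

Step 5
Reactants: 6 [(5S,6R)-5-(benzoyloxy)-6-hydroxycyclohexa-1,3-dien-1-yl]methyl benzoate
Product: 7 [(1S,2S,3S,6R)-3-(benzoyloxy)-2-hydroxy-7-oxabicyclo[4.1.0]hept-4-en-1-yl]methyl benzoate (target; oxirane, OH and OBz all cis)
Conditions: VO(acac)2 (5 mol %), t-BuOOH (1.5 equiv, in decane), CH2Cl2, 0 °C
Reagents that add atoms: tert-butyl hydroperoxide, CC(C)(C)OO
Why: Hydroxyl-directed epoxidation of an allylic alcohol: the free pseudoaxial hydroxyl of 6 binds the pentavalent vanadium alkylperoxide and delivers oxygen to the adjacent trisubstituted alkene on its own face, which sets both oxirane stereocentres (C1 and C6 of the target) syn to that hydroxyl in one event, while the distal disubstituted alkene, flanked only by the non-coordinating benzoate, should be left alone.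

**Compound list**

1 | bromobenzene | Brc1ccccc1 | starting material
2 | (1S,2S)-3-bromocyclohexa-3,5-diene-1,2-diol | BrC1=CC=C[C@H](O)[C@@H]1O | intermediate
3 | (tributylstannyl)methanol | CCCC[Sn](CCCC)(CCCC)CO | starting material
4 | (tributylstannyl)methyl benzoate | CCCC[Sn](CCCC)(CCCC)COC(=O)c1ccccc1 | intermediate
5 | [(5S,6R)-5,6-dihydroxycyclohexa-1,3-dien-1-yl]methyl benzoate | O=C(OCC1=CC=C[C@H](O)[C@@H]1O)c1ccccc1 | intermediate
6 | [(5S,6R)-5-(benzoyloxy)-6-hydroxycyclohexa-1,3-dien-1-yl]methyl benzoate | O=C(OCC1=CC=C[C@H](OC(=O)c2ccccc2)[C@@H]1O)c1ccccc1 | intermediate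
7 | [(1S,2S,3S,6R)-3-(benzoyloxy)-2-hydroxy-7-oxabicyclo[4.1.0]hept-4-en-1-yl]methyl benzoate | O=C(OC[C@@]12O[C@@H]1C=C[C@H](OC(=O)c1ccccc1)[C@@H]2O)c1ccccc1 | target

Total step count: 5. Longest linear sequence: 4 steps (steps 1, 3, 4, 5).

**Steps most likely to fail**

Step 3. Transfer of the sp3 benzoyloxymethyl group from tin may be slow. Butyl transfer, protodestannylation, ionisation of the newly formed dienylic benzoate by zerovalent palladium, or dehydrative aromatisation of the warmed diene-diol could then overtake the coupling. The fallback uses no organotin and brings the carbon in at the carboxyl oxidation level. Setting out from 2, Pd-catalysed methoxycarbonylation of the vinylic bromide (Pd(OAc)2, PPh3, CO 1 atm, Et3N, MeOH, 50 °C) should give methyl (5S,6R)-5,6-dihydroxycyclohexa-1,3-diene-1-carboxylate F1. Reduction of the ester with i-Bu2AlH (excess, CH2Cl2/THF, −78 °C) should give (1S,2R)-3-(hydroxymethyl)cyclohexa-3,5-diene-1,2-diol F2. Benzoylation of the primary and the distal secondary hydroxyl (BzCl 2.1 equiv, 2,4,6-collidine, CH2Cl2, −40 °C) rejoins the route at 6.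

Step 4. Acylation may fail to discriminate between the two secondary hydroxyls, the benzoyl group may migrate across the cis-diol under base, or a third benzoylation may set in. The fallback reverses the order of events. Setting out from 2, where the proximal hydroxyl is additionally deactivated by the neighbouring C–Br carbon, distal benzoylation (BzCl 1.05 equiv, 2,4,6-collidine, CH2Cl2, −40 °C) should give (1S,6S)-5-bromo-6-hydroxycyclohexa-2,4-dien-1-yl benzoate F3. Stille coupling of F3 with 4 under the conditions of step 3 rejoins the route at 6.

Step 5. Oxygen may be delivered to the wrong face or to the distal alkene, or the vanadium catalyst may oxidise the secondary allylic alcohol to the dienone or trigger dehydrative aromatisation. The fallback replaces the directed oxygen transfer by a stepwise anti addition and ring closure. Setting out from 6, NBS in aqueous THF at 0 °C should form the bromonium ion on the face opposite the two ring oxygens, and water should open it from the oxygen-bearing face. This should give the trans-bromohydrin [(1S,2R,5S,6S)-5-(benzoyloxy)-1-bromo-2,6-dihydroxycyclohex-3-en-1-yl]methyl benzoate F4 and/or its regioisomer [(1S,2S,5S,6S)-5-(benzoyloxy)-2-bromo-1,6-dihydroxycyclohex-3-en-1-yl]methyl benzoate F5. Both carry the new hydroxyl on the face of the ring oxygens and the bromine on the other face, so ring closure with Ag2O (CH2Cl2, rt) should convert either one into 7.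

Further compounds
F1 | step 3 | methyl (5S,6R)-5,6-dihydroxycyclohexa-1,3-diene-1-carboxylate | COC(=O)C1=CC=C[C@H](O)[C@@H]1O
F2 | step 3 | (1S,2R)-3-(hydroxymethyl)cyclohexa-3,5-diene-1,2-diol | OCC1=CC=C[C@H](O)[C@@H]1O
F3 | step 4 | (1S,6S)-5-bromo-6-hydroxycyclohexa-2,4-dien-1-yl benzoate | BrC1=CC=C[C@H](OC(=O)c2ccccc2)[C@@H]1O
F4 | step 5 | [(1S,2R,5S,6S)-5-(benzoyloxy)-1-bromo-2,6-dihydroxycyclohex-3-en-1-yl]methyl benzoate | O=C(OC[C@]1(Br)[C@H](O)C=C[C@H](OC(=O)c2ccccc2)[C@@H]1O)c1ccccc1
F5 | step 5 | [(1S,2S,5S,6S)-5-(benzoyloxy)-2-bromo-1,6-dihydroxycyclohex-3-en-1-yl]methyl benzoate | O=C(OC[C@@]1(O)[C@@H](Br)C=C[C@H](OC(=O)c2ccccc2)[C@@H]1O)c1ccccc1
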